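The phthalide is cut at two bonds of its benzo-fused γ-lactone ring, C3–C3a and C7a–C1. Adjacent ring carbons C3a and C7a carry C3 and C1, which are joined through O2, and the C7 methoxy group flanks C7a. A 3,5-dimethoxybenzyne can therefore accept a chiral α-lithiated O-alkyl carbamate at C3a and take its carbamoyl carbon at C7a. One operation forms both skeletal bonds, sets C3 and, after acid-induced loss of diisopropylamine, closes the lactone. The precursors are an iodo triflate aryne source and a C17 primary N,N-diisopropylcarbamate whose 1,4-diketone is masked as two dioxolanes.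

Key step: step 7

Remark: phthalide numbering is used (C1 carbonyl, O2, C3, C3a, C4–C7, C7a; side chain C1′–C16′), and (+)-sparteine is taken as a purchasable reagent.
Remark on the chemistry: a lithium alkoxide is not expected to expel lithium diisopropylamide from a hindered amide, so the anionic cascade is planned to end at the carbamoyl-shifted alkoxide and the lactone is closed by anhydrous acid within the same step.

Step 1
Reactants: 1 2-methylfuran; 2 12-bromododecan-1-ol
Product: 4 12-(5-methylfuran-2-yl)dodecan-1-ol, via (5-methylfuran-2-yl)lithium 3 (not isolated)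
Conditions: n-BuLi (2.5 equiv), THF, −78 → 0 °C; then 2, 0 °C → rt; aq. NH4Cl
Reagents that add atoms: none
Why: Lithiation of 2-methylfuran at C5 and SN2 alkylation by the primary bromide is the classical route to 2-alkyl-5-methylfurans; one extra equivalent of the cheap furyllithium removes the hydroxyl proton, and the lithium alkoxide formed is too poor a nucleophile to compete.

Step 2
Reactants: 4 12-(5-methylfuran-2-yl)dodecan-1-ol; 5 N,N-diisopropylcarbamoyl chloride
Product: 6 12-(5-methylfuran-2-yl)dodecyl N,N-diisopropylcarbamate
Conditions: Et3N, CH2Cl2, reflux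
Reagents that add atoms: none
Why: O-Carbamoylation of the primary alcohol (nucleophilic acyl substitution) installs the hindered carbamate early, so that it also shields the hydroxyl from esterification and acetal exchange in the two acid steps that follow.

Step 3
Reactants: 6 12-(5-methylfuran-2-yl)dodecyl N,N-diisopropylcarbamate
Product: 7 13,16-dioxoheptadecyl N,N-diisopropylcarbamate
Conditions: AcOH/H2O (2:1), H2SO4 (cat.), 110 °C
Reagents that add atoms: water, O
Why: Acid-catalysed hydrolytic ring opening of a 2,5-dialkylfuran (reverse Paal–Knorr reaction) should unveil the 1,4-diketone, while the primary N,N-diisopropylcarbamate is inert to hot aqueous acid.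

Step 4
Reactants: 7 13,16-dioxoheptadecyl N,N-diisopropylcarbamate
Product: 8 13,16-bis(ethylenedioxy)heptadecyl N,N-diisopropylcarbamate
Conditions: Me3SiOCH2CH2OSiMe3 (3 equiv), TMSOTf (cat.), CH2Cl2, −78 → −20 °C; pyridine quench
Reagents that add atoms: 1,2-bis(trimethylsilyloxy)ethane, C[Si](C)(C)OCCO[Si](C)(C)C
Why: Silyl triflate-catalysed ketalisation under aprotic conditions at low temperature should convert both ketones into dioxolanes without the heat and protic acid that would return a 1,4-diketone to the furan by Paal–Knorr cyclodehydration.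

Step 5
Reactants: 9 3,5-dimethoxyphenol
Product: 10 2-iodo-3,5-dimethoxyphenol
Conditions: N-iodosuccinimide (1.0 equiv, added slowly), CH2Cl2, −20 → 0 °C
Reagents that add atoms: N-iodosuccinimide, O=C1CCC(=O)N1I
Why: Electrophilic aromatic iodination in a non-polar solvent should deliver the hydrogen-bonded reagent to C2 (ortho to the hydroxyl, para to a methoxy group) in preference to the more hindered C4 between the two methoxy groups.

Step 6
Reactants: 10 2-iodo-3,5-dimethoxyphenol
Product: 11 2-iodo-3,5-dimethoxyphenyl trifluoromethanesulfonate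
Conditions: Tf2O, pyridine, CH2Cl2, 0 °C
Reagents that add atoms: trifluoromethanesulfonic anhydride, O=S(=O)(OS(=O)(=O)C(F)(F)F)C(F)(F)F
Why: Routine O-triflation of the phenol gives the ortho-iodoaryl triflate, an aryne source that can be triggered by iodine–lithium exchange at −78 °C.

Step 7
Reactants: 8 13,16-bis(ethylenedioxy)heptadecyl N,N-diisopropylcarbamate; 11 2-iodo-3,5-dimethoxyphenyl trifluoromethanesulfonate
Product: 16 (S)-5,7-dimethoxy-3-[12,15-bis(ethylenedioxy)hexadecyl]phthalide, via lithiated carbamate 12 (not isolated), via 3,5-dimethoxybenzyne 13 (not isolated), via aryllithium 14 (not isolated), via hydroxy amide 15 (not isolated)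
Conditions: s-BuLi (1.3 equiv), (+)-sparteine (1.3 equiv), Et2O, −78 °C, 5 h; 11 (1.5 equiv), then n-BuLi (1.2 equiv, dropwise), −78 °C → rt; aq. NH4Cl work-up; then TsOH·H2O (2 equiv), HOCH2CH2OH, PhMe, reflux with azeotropic removal of water
Reagents that add atoms: none
Why: Proposed new method: s-BuLi/(+)-sparteine removes the pro-R hydrogen at the carbinol carbon of 8 to give the chelated, configurationally stable organolithium 12, and iodine–lithium exchange on 11 followed by immediate loss of lithium triflate releases aryne 13 at −78 °C; 12 then adds across the strained triple bond (new bond C3–C3a), the C7a aryllithium 14 attacks the carbamate carbonyl through a five-membered transition state (new bond C7a–C1), and the tetrahedral intermediate opens to the alkoxide of 15, a 1,4 oxygen-to-carbon carbamoyl shift. The closest known reaction types are carbolithiation of arynes with capture of the aryl anion, sparteine-mediated lithiation–substitution of O-alkyl carbamates and anionic Fries-type carbamoyl migrations; their combination on one substrate has no precedent. Since a lithium alkoxide should not displace lithium diisopropylamide from the hindered amide, the lactone is closed in the same step by acid: the C3 hydroxyl adds to the twisted amide carbonyl (5-exo-trig, as is the preceding C7a-to-C1 attack) and diisopropylamine leaves, in a glycol medium with water removal that keeps both dioxolanes. C3 is controlled by the diamine on lithium: the R-configured carbanion is expected to react with retention, as unstabilised α-oxy alkyllithiums do with other electrophiles, to give S, and the centre should not ionise under the acid because both methoxy groups are meta to it. The step needs regioselectivity at the aryne, secured by the C7 methoxy group, whose inductive pull sends the carbanion to the remote carbon C3a and places the aryl anion on C7a; it also needs 12 to outrun n-BuLi, which is addressed by adding n-BuLi slowly to an excess of 11 so that exchange is faster than addition.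

Step 8
Reactants: 16 (S)-5,7-dimethoxy-3-[12,15-bis(ethylenedioxy)hexadecyl]phthalide
Product: 17 CJ-13,103, (S)-3-(12,15-dioxohexadecyl)-5,7-dimethoxyphthalide
Conditions: 1 M HCl (aq.), THF, rt
Reagents that add atoms: water, O
Why: Acid-catalysed acetal hydrolysis at room temperature should release the 1,4-diketone, while the lactone, the aryl methyl ethers and the unactivated benzylic C3 centre are untouched and aqueous medium disfavours furan formation.

Compound list
1 | 2-methylfuran | Cc1ccco1 | starting material
2 | 12-bromododecan-1-ol | OCCCCCCCCCCCCBr | starting material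
3 | (5-methylfuran-2-yl)lithium | Cc1ccc([Li])o1 | intermediate
4 | 12-(5-methylfuran-2-yl)dodecan-1-ol | Cc1ccc(CCCCCCCCCCCCO)o1 | intermediate
5 | N,N-diisopropylcarbamoyl chloride | CC(C)N(C(C)C)C(Cl)=O | starting material
6 | 12-(5-methylfuran-2-yl)dodecyl N,N-diisopropylcarbamate | CC(C)N(C(C)C)C(=O)OCCCCCCCCCCCCc1ccc(C)o1 | intermediate
7 | 13,16-dioxoheptadecyl N,N-diisopropylcarbamate | CC(C)N(C(C)C)C(=O)OCCCCCCCCCCCCC(=O)CCC(C)=O | intermediate
8 | 13,16-bis(ethylenedioxy)heptadecyl N,N-diisopropylcarbamate (bis(1,3-dioxolane) of 7) | CC(C)N(C(C)C)C(=O)OCCCCCCCCCCCCC1(CCC2(C)OCCO2)OCCO1 | intermediate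
9 | 3,5-dimethoxyphenol | COc1cc(O)cc(OC)c1 | starting material
10 | 2-iodo-3,5-dimethoxyphenol | COc1cc(O)c(I)c(OC)c1 | intermediate
11 | 2-iodo-3,5-dimethoxyphenyl trifluoromethanesulfonate | COc1cc(OC)c(I)c(OS(=O)(=O)C(F)(F)F)c1 | intermediate
12 | (R)-1-lithio-13,16-bis(ethylenedioxy)heptadecyl N,N-diisopropylcarbamate (lithium bound to (+)-sparteine, not drawn) | [Li][C@H](CCCCCCCCCCCC1(CCC2(C)OCCO2)OCCO1)OC(=O)N(C(C)C)C(C)C | intermediate
13 | 3,5-dimethoxybenzyne (1,2-didehydro-3,5-dimethoxybenzene) | COC1=CC(OC)=CC#C1 | intermediate
14 | (S)-1-(2-lithio-3,5-dimethoxyphenyl)-13,16-bis(ethylenedioxy)heptadecyl N,N-diisopropylcarbamate | COc1cc(OC)c([Li])c(c1)[C@H](CCCCCCCCCCCC2(CCC3(C)OCCO3)OCCO2)OC(=O)N(C(C)C)C(C)C | intermediate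
15 | (S)-2-[1-hydroxy-13,16-bis(ethylenedioxy)heptadecyl]-4,6-dimethoxy-N,N-diisopropylbenzamide (formed first as its lithium alkoxide) | COc1cc(OC)c(C(=O)N(C(C)C)C(C)C)c(c1)[C@H](CCCCCCCCCCCC2(CCC3(C)OCCO3)OCCO2)O | intermediate
16 | (S)-5,7-dimethoxy-3-[12,15-bis(ethylenedioxy)hexadecyl]phthalide (bis(1,3-dioxolane) of 17) | COc1cc(OC)c2c(c1)[C@H](CCCCCCCCCCCC3(CCC4(C)OCCO4)OCCO3)OC2=O | intermediate
17 | CJ-13,103, (S)-3-(12,15-dioxohexadecyl)-5,7-dimethoxyphthalide | COc1cc(OC)c2c(c1)[C@H](CCCCCCCCCCCC(=O)CCC(C)=O)OC2=O | target

Total step count: 8. Longest linear sequence: 6 steps (steps 1, 2, 3, 4, 7, 8).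

Steps most likely to fail

1. Step 7 (Proposed new method). What may go wrong:
- The sparteine-bound secondary carbanion may lose the race for the aryne to n-BuLi, residual s-BuLi or aryllithium 14, giving butylated arenes and biaryls.
- The carbanion may itself undergo iodine–lithium exchange with 11.
- It may add with erosion of configuration.
- The acid closure of the hindered amide may be slow.

Fallback with known chemistry, setting out from 8 and returning at 16. Compound 8 is lithiated as in step 7 (s-BuLi, (+)-sparteine, Et2O, −78 °C) and trapped with purchased 2-(3,5-dimethoxyphenyl)-4,4,5,5-tetramethyl-1,3,2-dioxaborolane. Warming with MgBr2·OEt2 should induce the stereospecific 1,2-migration (retention at boron capture, inversion on migration) to the boronic ester (S)-2-[1-(3,5-dimethoxyphenyl)-13,16-bis(ethylenedioxy)heptadecyl]-4,4,5,5-tetramethyl-1,3,2-dioxaborolane F1. Oxidation with NaOH/H2O2 should give (S)-1-(3,5-dimethoxyphenyl)-13,16-bis(ethylenedioxy)heptadecan-1-ol F2 with the same spatial arrangement at the carbinol as in 16. Bromination with N-bromosuccinimide (MeCN, 0 °C) at the position ortho to the side chain and para to a methoxy group should give (S)-1-(2-bromo-3,5-dimethoxyphenyl)-13,16-bis(ethylenedioxy)heptadecan-1-ol F3. Carbonylative lactonisation (Pd(OAc)2, Xantphos, CO at 1 atm, Et3N, PhMe, 90 °C) should then close the phthalide to 16.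

2. Step 5. What may go wrong: iodination at C4 between the methoxy groups and double iodination compete with attack at C2, and the isomers may be hard to separate.

Fallback by directed ortho-metalation, setting out from 9 and returning at 10. Compound 9 is carbamoylated (ClC(O)NEt2, K2CO3, MeCN, reflux) to 3,5-dimethoxyphenyl N,N-diethylcarbamate F4. Lithiation with s-BuLi/TMEDA (THF, −78 °C) should occur at the site flanked by the carbamate and a methoxy group, and an iodine quench at −78 °C should give 2-iodo-3,5-dimethoxyphenyl N,N-diethylcarbamate F5. Hydrolysis (NaOH, EtOH, reflux) returns 10.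

3. Step 1. What may go wrong: the lithium alkoxide formed from 2 may build mixed aggregates with 3 that retard substitution at the bromide, so that elimination and unreacted bromide dominate.

Fallback by masking the hydroxyl first, setting out from 2 and 5 and returning at 6 (step 2 is then skipped). Compound 2 is carbamoylated with 5 (NaH, THF, 0 °C → rt) to 12-bromododecyl N,N-diisopropylcarbamate F6. Its bromide is then displaced by 3 (from 1 and n-BuLi; THF, 0 °C → rt) to give 6 directly.

Further compounds
F1 | step 7 | (S)-2-[1-(3,5-dimethoxyphenyl)-13,16-bis(ethylenedioxy)heptadecyl]-4,4,5,5-tetramethyl-1,3,2-dioxaborolane | COc1cc(OC)cc(c1)[C@H](CCCCCCCCCCCC2(CCC3(C)OCCO3)OCCO2)B4OC(C)(C)C(C)(C)O4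
F2 | step 7 | (S)-1-(3,5-dimethoxyphenyl)-13,16-bis(ethylenedioxy)heptadecan-1-ol | COc1cc(OC)cc(c1)[C@H](CCCCCCCCCCCC2(CCC3(C)OCCO3)OCCO2)O
F3 | step 7 | (S)-1-(2-bromo-3,5-dimethoxyphenyl)-13,16-bis(ethylenedioxy)heptadecan-1-ol | COc1cc(OC)c(Br)c(c1)[C@H](CCCCCCCCCCCC2(CCC3(C)OCCO3)OCCO2)O
F4 | step 5 | 3,5-dimethoxyphenyl N,N-diethylcarbamate | CCN(CC)C(=O)Oc1cc(OC)cc(OC)c1
F5 | step 5 | 2-iodo-3,5-dimethoxyphenyl N,N-diethylcarbamate | CCN(CC)C(=O)Oc1cc(OC)cc(OC)c1I
F6 | step 1 | 12-bromododecyl N,N-diisopropylcarbamate | CC(C)N(C(C)C)C(=O)OCCCCCCCCCCCCBr
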